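**Retrosynthetic overview**

- Feature: the six-membered ring (C1 ketone, C2=C3 methyl enol ether, C4 mixed aryl methyl ketal, C5 H2, C6 allyl) is the 3-O-methyl enol ether of a cyclohexane-1,3-dione (C1, C3) whose C4 carries both ketal oxygens.
- Late disconnections: C6–allyl (enolate alkylation, last step) and O3–CH3 (enol ether formation).
- Ring disconnection: C4–C5 and C2–C3 together, by a Michael–Claisen annulation of the enolate of an N-[aryloxy(methoxy)acetyl]oxazolidinone with methyl vinyl ketone; this also sets C4.
- The imide comes from 2-allyl-4,5-dimethoxyphenol (O-allylation and Claisen rearrangement of 3,4-dimethoxyphenol), methyl chloro(methoxy)acetate and (S)-4-benzyloxazolidin-2-one.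
- Ring order: the arene is bought; the cyclohexenone ring is the only ring formed (step 7).

Key step: step 7

Remark: the acetal carbon of 6, 8, 9, 11 and 12 is stereogenic; these compounds are used as racemates (12 as the epimer mixture), because this centre becomes planar in enolate 14. Ring numbering throughout: C1 ketone, C2=C3, C4 ketal, C5, C6.

**Route**

Step 1
Reactants: 1 3,4-dimethoxyphenol; 2 allyl bromide
Product: 3 4-(allyloxy)-1,2-dimethoxybenzene
Conditions: K2CO3, acetone, reflux
Reagents that add atoms: none
Why: Williamson ether synthesis; the phenoxide formed with K2CO3 in acetone is alkylated on oxygen by the allylic bromide.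

Step 2
Reactants: 3 4-(allyloxy)-1,2-dimethoxybenzene
Product: 4 2-allyl-4,5-dimethoxyphenol
Conditions: PhNEt2, 200 °C
Reagents that add atoms: none
Why: Aromatic Claisen rearrangement; the [3,3] shift should go to the ortho carbon that is not flanked by a methoxy group, and tautomerisation of the dienone restores the phenol.

Step 3
Reactants: 5 methyl dimethoxyacetate
Product: 6 methyl 2-chloro-2-methoxyacetate
Conditions: AcCl, I2 (cat.), 55 °C; distillation
Reagents that add atoms: acetyl chloride, CC(=O)Cl
Why: Iodine-catalysed cleavage of one acetal C–OMe bond by acetyl chloride (acetal to α-chloro ether exchange) gives the α-chloro ether and methyl acetate, the standard preparation of this reagent.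

Step 4
Reactants: 4 2-allyl-4,5-dimethoxyphenol; 6 methyl 2-chloro-2-methoxyacetate
Product: 8 methyl 2-(2-allyl-4,5-dimethoxyphenoxy)-2-methoxyacetate, via sodium 2-allyl-4,5-dimethoxyphenoxide 7 (not isolated)
Conditions: NaH, THF, 0 °C; then 6, 0 °C → rt
Reagents that add atoms: none
Why: O-Alkylation of a phenoxide by an α-chloro ether (the reaction type of MOM ether formation); the chloride is activated by the adjacent methoxy oxygen, and no acid is present that could scramble the new mixed acetal.

Step 5
Reactants: 8 methyl 2-(2-allyl-4,5-dimethoxyphenoxy)-2-methoxyacetate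
Product: 9 2-(2-allyl-4,5-dimethoxyphenoxy)-2-methoxyacetic acid
Conditions: LiOH·H2O, THF–H2O, 0 °C → rt; then 1 M HCl to pH 3, 0 °C
Reagents that add atoms: lithium hydroxide, [Li+].[OH-]
Why: Saponification of an inductively activated methyl ester; the acetal is inert to hydroxide and should tolerate the brief cold acidification because an oxocarbenium ion next to the carboxyl group is strongly disfavoured.

Step 6
Reactants: 9 2-(2-allyl-4,5-dimethoxyphenoxy)-2-methoxyacetic acid; 10 (S)-4-benzyloxazolidin-2-one
Product: 12 (4S)-3-[2-(2-allyl-4,5-dimethoxyphenoxy)-2-methoxyacetyl]-4-benzyloxazolidin-2-one, via mixed pivalic anhydride 11 (not isolated)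
Conditions: t-BuCOCl, Et3N, THF, −20 °C; then LiCl, 10, −20 °C → rt
Reagents that add atoms: none
Why: N-Acylation of the oxazolidinone through the mixed pivalic anhydride (LiCl/Et3N protocol); the oxazolidinone attacks the dioxygenated acyl carbon, which is less hindered and more electrophilic than the pivaloyl carbon, and the epimer mixture at the acetal carbon is of no consequence.

Step 7
Reactants: 12 (4S)-3-[2-(2-allyl-4,5-dimethoxyphenoxy)-2-methoxyacetyl]-4-benzyloxazolidin-2-one; 13 methyl vinyl ketone
Product: 16 (4R)-4-(2-allyl-4,5-dimethoxyphenoxy)-4-methoxycyclohexane-1,3-dione, via sodium imide enolate 14 (not isolated), via Michael adduct enolate 15 (not isolated)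
Conditions: NaN(SiMe3)2 (1.05 equiv), THF, −78 °C; 13 (1.1 equiv), −78 °C; NaN(SiMe3)2 (1.1 equiv), −78 → 0 °C; AcOH, then aq. NaH2PO4
Reagents that add atoms: none
Why: Proposed new method: NaN(SiMe3)2 removes the α-H of 12, which is activated by two oxygens and the imide, to give the chelated tetrasubstituted sodium enolate 14, which adds 1,4 to 13 and forms C4–C5 and the quaternary mixed ketal; HN(SiMe3)2 then shuttles a proton so that the methyl (C2) enolate of 15 forms and attacks the imide carbonyl, closing ring C1–C6 by a 6-exo-trig C-acylation (bond C2–C3) with loss of the oxazolidinone, and deprotonation of the dione at C2 pulls both equilibria, and any O-acylated enol lactone, to 16. The closest known reactions are the Michael–Claisen annulation of ester or ketone enolates with enones or acrylates to cyclohexane-1,3-diones, the alkylation of sodium enolates of N-(alkoxyacetyl)oxazolidinones, and Dieckmann-type closures that expel an oxazolidinone; what is new is their combination on an α,α-dioxygenated imide. C4 is controlled by the auxiliary: in the sodium-chelated enolate the benzyl group shields one face, and with the aryloxy group cis to O–Na and the small methoxy group next to the auxiliary (least allylic strain) attack of 13 on the open face should give (4R), the same facial sense as the known allylation of the propionyl imide to its (2R) product. The step needs one enolate geometry, 1,4- over 1,2-addition and C- over O-acylation; the first rests on the size difference between OMe and the ortho-substituted aryloxy group, the second on the hindered, stabilised enolate, and the third on thermodynamic control by the second equivalent of base. All of this runs under basic conditions, so the mixed ketal cannot ionise or exchange, and the auxiliary 10 is recovered.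

Step 8
Reactants: 16 (4R)-4-(2-allyl-4,5-dimethoxyphenoxy)-4-methoxycyclohexane-1,3-dione
Product: 17 (4R)-4-(2-allyl-4,5-dimethoxyphenoxy)-3,4-dimethoxycyclohex-2-en-1-one
Conditions: Me3SiCHN2, toluene–MeOH (4:1), 0 °C → rt; chromatography
Reagents that add atoms: (trimethylsilyl)diazomethane, C[Si](C)(C)C=[N+]=[N-]
Why: Methylation of a cyclic 1,3-dione (vinylogous acid) by (trimethylsilyl)diazomethane in methanol is a neutral O-alkylation that leaves the mixed ketal and both allyl groups untouched; the two enol oxygens are not strongly differentiated, so 17 has to be separated by chromatography from its O1-methyl regioisomer.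

Step 9
Reactants: 17 (4R)-4-(2-allyl-4,5-dimethoxyphenoxy)-3,4-dimethoxycyclohex-2-en-1-one; 2 allyl bromide
Product: 19 (4R,6R)-6-allyl-4-(2-allyl-4,5-dimethoxyphenoxy)-3,4-dimethoxycyclohex-2-en-1-one, via lithium dienolate 18 (not isolated)
Conditions: LiN(i-Pr)2, THF, −78 °C; then 2, DMPU, −78 → −40 °C
Reagents that add atoms: none
Why: Kinetic α′-deprotonation and alkylation of a 3-alkoxy enone (Stork–Danheiser-type enolate alkylation): C6 is the only enolisable position because C4 is quaternary, and allyl bromide should enter anti to the aryloxy group at C4, which is expected to sit pseudoaxial (away from the C3 methoxy group, C–O bond aligned with the dienolate π system), so that (6R) with allyl trans to aryloxy results.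

**Compound list**

1 | 3,4-dimethoxyphenol | COc1ccc(O)cc1OC | starting material
2 | allyl bromide | C=CCBr | starting material
3 | 4-(allyloxy)-1,2-dimethoxybenzene | C=CCOc1ccc(OC)c(OC)c1 | intermediate
4 | 2-allyl-4,5-dimethoxyphenol | C=CCc1cc(OC)c(OC)cc1O | intermediate
5 | methyl dimethoxyacetate | COC(OC)C(=O)OC | starting material
6 | methyl 2-chloro-2-methoxyacetate (racemic) | COC(Cl)C(=O)OC | intermediate
7 | sodium 2-allyl-4,5-dimethoxyphenoxide | C=CCc1cc(OC)c(OC)cc1[O-].[Na+] | intermediate (not isolated)
8 | methyl 2-(2-allyl-4,5-dimethoxyphenoxy)-2-methoxyacetate (racemic) | C=CCc1cc(OC)c(OC)cc1OC(OC)C(=O)OC | intermediate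
9 | 2-(2-allyl-4,5-dimethoxyphenoxy)-2-methoxyacetic acid (racemic) | C=CCc1cc(OC)c(OC)cc1OC(OC)C(=O)O | intermediate
10 | (S)-4-benzyloxazolidin-2-one | O=C1N[C@@H](Cc2ccccc2)CO1 | starting material
11 | 2-(2-allyl-4,5-dimethoxyphenoxy)-2-methoxyacetic pivalic anhydride (racemic) | C=CCc1cc(OC)c(OC)cc1OC(OC)C(=O)OC(=O)C(C)(C)C | intermediate (not isolated)
12 | (4S)-3-[2-(2-allyl-4,5-dimethoxyphenoxy)-2-methoxyacetyl]-4-benzyloxazolidin-2-one (both acetal epimers) | C=CCc1cc(OC)c(OC)cc1OC(OC)C(=O)N1[C@@H](Cc2ccccc2)COC1=O | intermediate
13 | methyl vinyl ketone | CC(=O)C=C | starting material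
14 | sodium (Z)-enolate of 12 (aryloxy cis to O–Na, methoxy cis to N) | C=CCc1cc(OC)c(OC)cc1O/C(OC)=C(\[O-])N1[C@@H](Cc2ccccc2)COC1=O.[Na+] | intermediate (not isolated)
15 | sodium enolate of (4S)-3-[(2R)-2-(2-allyl-4,5-dimethoxyphenoxy)-2-methoxy-5-oxohexanoyl]-4-benzyloxazolidin-2-one | C=CCc1cc(OC)c(OC)cc1O[C@](OC)(CC=C(C)[O-])C(=O)N1[C@@H](Cc2ccccc2)COC1=O.[Na+] | intermediate (not isolated)
16 | (4R)-4-(2-allyl-4,5-dimethoxyphenoxy)-4-methoxycyclohexane-1,3-dione | C=CCc1cc(OC)c(OC)cc1O[C@]1(OC)CCC(=O)CC1=O | intermediate
17 | (4R)-4-(2-allyl-4,5-dimethoxyphenoxy)-3,4-dimethoxycyclohex-2-en-1-one | C=CCc1cc(OC)c(OC)cc1O[C@]1(OC)CCC(=O)C=C1OC | intermediate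
18 | lithium dienolate of 17 (C6=C1–OLi) | C=CCc1cc(OC)c(OC)cc1O[C@]1(OC)CC=C([O-])C=C1OC.[Li+] | intermediate (not isolated)
19 | (4R,6R)-6-allyl-4-(2-allyl-4,5-dimethoxyphenoxy)-3,4-dimethoxycyclohex-2-en-1-one | C=CCc1cc(OC)c(OC)cc1O[C@]1(OC)C[C@@H](CC=C)C(=O)C=C1OC | target

**Step count**

Total steps: 9. Longest linear sequence: 8 steps (1 → 3 → 4 → 8 → 9 → 12 → 16 → 17 → 19); step 3 is a one-step side branch.

**Steps most likely to fail**

1. Step 7 (the proposed new method). Enolisation of the α,α-disubstituted imide may be slow or give both enolate geometries, because one α-substituent must lie next to the auxiliary; this would erode the enantiomeric purity at C4. Methyl vinyl ketone may also polymerise or add 1,2, and the sequence may stall before C-acylation. The fallback uses known chemistry and gives up auxiliary control. It sets out from ester 8 and rejoins at 16, so steps 5 and 6 are not needed. Ester 8 is deprotonated with LiN(i-Pr)2 in THF at −78 °C, 13 is added, and the mixture is warmed with KOt-Bu to complete the Claisen closure (the established Michael–Claisen annulation of an ester enolate with an enone). This gives racemic 4-(2-allyl-4,5-dimethoxyphenoxy)-4-methoxycyclohexane-1,3-dione F1. Preparative chromatography on a chiral polysaccharide phase then separates 16 from (4S)-4-(2-allyl-4,5-dimethoxyphenoxy)-4-methoxycyclohexane-1,3-dione F2.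

2. Step 8. Methylation may occur largely at the wrong enol oxygen (O1, remote from the ketal), since neither sterics nor electronics clearly favour O3. The fallback moves the selectivity from the methylation to a hydrolysis; it sets out from 16 and rejoins at 17. Dione 16 is methylated unselectively (Me2SO4, K2CO3, acetone) to a mixture of 17 and (6R)-6-(2-allyl-4,5-dimethoxyphenoxy)-3,6-dimethoxycyclohex-2-en-1-one F3. The mixture is treated with LiOH in THF–H2O at 0 °C → rt. Hydroxide should add to the unhindered methoxy-bearing carbon of the regioisomer much faster than to C3 of 17, which is flanked by the quaternary ketal. The regioisomer is thus hydrolysed back to the water-soluble enolate of 16, 17 is extracted, and recovered 16 is methylated again.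

3. Step 9. Facial selectivity in the alkylation of dienolate 18 may be poor if the aryloxy group does not hold the pseudoaxial position, and a second allylation at C6 may compete. The fallback replaces substrate control by catalyst control; it sets out from 17 and rejoins at 19. Treatment of 17 with LiN(SiMe3)2 and TMEDA, then allyl chloroformate, gives allyl (4R)-4-(2-allyl-4,5-dimethoxyphenoxy)-4,5-dimethoxycyclohexa-1,5-dien-1-yl carbonate F4. Decarboxylative allylation with Pd2(dba)3·CHCl3 (zerovalent palladium) and a chiral Trost bisphosphine ligand then delivers the allyl group to C6 under neutral conditions. The ligand enantiomer is chosen by screening so that the catalyst selects the C6 face that gives 19.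

**Further compounds**

F1 | step 7 | racemic 4-(2-allyl-4,5-dimethoxyphenoxy)-4-methoxycyclohexane-1,3-dione | C=CCc1cc(OC)c(OC)cc1OC1(OC)CCC(=O)CC1=O
F2 | step 7 | (4S)-4-(2-allyl-4,5-dimethoxyphenoxy)-4-methoxycyclohexane-1,3-dione | C=CCc1cc(OC)c(OC)cc1O[C@@]1(OC)CCC(=O)CC1=O
F3 | step 8 | (6R)-6-(2-allyl-4,5-dimethoxyphenoxy)-3,6-dimethoxycyclohex-2-en-1-one | C=CCc1cc(OC)c(OC)cc1O[C@]1(OC)CCC(OC)=CC1=O
F4 | step 9 | allyl (4R)-4-(2-allyl-4,5-dimethoxyphenoxy)-4,5-dimethoxycyclohexa-1,5-dien-1-yl carbonate | C=CCc1cc(OC)c(OC)cc1O[C@]1(OC)CC=C(OC(=O)OCC=C)C=C1OC
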